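## Analysis of the target

The target 17 is a carbon–carbon linked biflavonoid. A 5,7,4'-trihydroxyflavone (benzo ring A, pyranone ring C, aryl ring B; apigenin-type) is bonded through C3 to C6'' of a (2R,3R)-5,7,4'-trihydroxyflavan-3-ol (benzo ring D, dihydropyran ring F, aryl ring E; epiafzelechin-type). The only stereocentres are the adjacent C2'' and C3'' of ring F, in the 2,3-cis relation, which is the less stable one. C2'' is benzylic to a para-oxygenated ring and bonded to O1'', so it can epimerise by ring opening once ring E is electron-rich. The C3–C6'' bond is tetra-ortho-substituted: C6'' lies between C5''–OH and C7''–OH, and C3 between the C4 carbonyl and C2 bearing ring B. Ring D has two nucleophilic positions, C6'' and C8'', and electrophiles and metalation normally favour C8''. The feature used here is that C6'' carries one carbon substituent (C3 of ring C) flanked by two phenolic oxygens (O5'', O7'') and para to the ring oxygen O1''. That is the pattern of the formyl carbon of a symmetric 2,4,6-trioxygenated benzaldehyde, so C3 can enter as that formyl carbon and ring C can be built around it. Six phenols, a secondary alcohol, a base-sensitive chromone and ring D phenols that could add to C2 under base make a neutral final deprotection advisable.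

## Retrosynthetic reasoning

**17 back to 15.** The four phenols of rings A and D are carried as benzyl ethers (16) and removed last by hydrogenolysis. The phenols of rings B and E are carried as pivalates (15) and removed just before. The pivalate is electron-withdrawing, which keeps every benzylic C–O stage of the ring F synthesis from ionising. The forward steps must leave the chromone and C2'' untouched.

**15 back to 12 and 13 (key disconnection).** Ring C is cut at C3–C4 and O1–C2. This gives diazoketone 12, which already carries ring D on the future C3 and ring B on the future C2, and salicylaldehyde 13, which brings ring A, C4 and O1. The cut is placed here and not at C3–C6'' because the hindered bond to ring D then never has to be made between two sp2 carbons. The forward reaction has to join the formyl carbon of 13 to the carbene carbon of 12 and close the pyranone by dehydration of diketone 14. No regiochemical question arises.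

**12 back to 8 and 2.** The diazo group comes from the methylene of ketone 11 by diazo transfer. Ketone 11 is cut between the future C3 and C2: the formyl carbon of aldehyde 8 becomes the methylene, and aldehyde 2 supplies the carbonyl and ring B. The forward reaction is a formyl C–H insertion of the diazoalkane 10, generated from sulfonylhydrazone 9.

**8 back to 6.** Ring F is cut at C4''–C4a''. Benzyl ethers are removed to give 7, and 7 is opened to the aryl oxiranylmethyl ether 6. The forward reaction is a 6-endo Friedel–Crafts attack of ring D on the terminal oxirane carbon. The two ring positions ortho to the ether oxygen of 6 are equivalent, so the formyl group must end on C6''.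

**6 back to 4 and 5.** The O1''–C2'' bond is cut to give epoxy alcohol 4 and the symmetric trihydroxybenzaldehyde 5. The hydroxyl of 5 para to the formyl group is the most acidic and the only one not hydrogen-bonded, so it is etherified without protecting groups. The forward reaction must invert the carbinol carbon.

**4 back to 1.** Both stereocentres are set together in 4 by a tartrate-controlled epoxidation that resolves the racemic allylic alcohol 3. Alcohol 3 comes from aldehyde 2 and a vinyl Grignard reagent, and 2 from 1 by acylation.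

**13 back to 5.** Aldehyde 13 is the bis-benzyl ether of 5. Compound 5 therefore supplies rings A and D, and compound 2 supplies rings B and E.

## Alternatives that were turned down

**Alternative 1:** The textbook disconnection cuts the C3–C6'' bond between two finished halves. The forward key step is a Suzuki–Miyaura coupling of 3-iodoflavone A1 with flavan-6-yl boronate A2. It was turned down for three reasons:
- The bond is tetra-ortho-substituted, and a 2,6-dialkoxyarylboronate loses boron by protonolysis faster than it transmetalates.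
- A2 needs functionalisation at C6'' of a 5,7-dialkoxyflavan, where C8'' reacts first, so blocking steps are added.
- A2 also needs its own seven- to eight-step synthesis of the cis-flavan-3-ol, and the riskiest step comes last with both halves invested.

**Alternative 2:** Ring F is cut last (C4''–C4a'' and O1''–C2'') from the flavone-bearing phenol A3. The forward sequence is acid-catalysed C-cinnamylation, osmium-catalysed asymmetric dihydroxylation, cyclisation to the 2,3-trans flavan-3-ol, oxidation to ketone A4 and reduction with a hindered borohydride to the cis alcohol. It was turned down because six to seven linear steps run on the most advanced intermediate. The trans-to-cis correction also needs a hydride reagent in the presence of the chromone enone, and A3 still contains the hindered biaryl bond.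

**Alternative 3:** O1–C2 and C3–C6'' are cut together. The forward step is an oxypalladation and reductive elimination cascade of ynone A5 with 6-bromoflavan A6 under zerovalent palladium. It was turned down because the phenoxide of A5 cyclises onto the ynone without metal to the 3-unsubstituted flavone, faster than an electron-rich, doubly ortho-substituted arylpalladium species can engage the alkyne. A6 also has the same C6'' regiochemistry problem as A2.

Key step: step 10

Assumption: the C3–C6'' axis has no descriptor in the target structure and is treated as not configurationally defined; if rotation is slow, 15 to 17 are expected as interconverting rotamers.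

## Route

Step 1
Reactants: 1 4-hydroxybenzaldehyde
Product: 2 4-formylphenyl 2,2-dimethylpropanoate
Conditions: PivCl, Et3N, DMAP (cat.), CH2Cl2, 0 °C to rt
Reagents that add atoms: pivaloyl chloride, CC(C)(C)C(Cl)=O
Why: Esterification of the phenol; the pivalate makes the para oxygen of rings B and E electron-withdrawing, so the benzylic carbinol, ether and C2''–O1'' stages of steps 3 to 5 and 10 should not ionise, and it is hindered enough to survive step 2.

Step 2
Reactants: 2 4-formylphenyl 2,2-dimethylpropanoate
Product: 3 rac-4-(1-hydroxyprop-2-en-1-yl)phenyl 2,2-dimethylpropanoate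
Conditions: CH2=CHMgBr (1.05 equiv), THF, −78 °C; aq. NH4Cl
Reagents that add atoms: vinylmagnesium bromide, C=C[Mg]Br
Why: Grignard 1,2-addition to the aldehyde, which at −78 °C should be much faster than attack on the hindered aryl ester; the carbinol is formed racemic and is resolved in step 3.

Step 3
Reactants: 3 rac-4-(1-hydroxyprop-2-en-1-yl)phenyl 2,2-dimethylpropanoate
Product: 4 4-{(S)-hydroxy[(2R)-oxiran-2-yl]methyl}phenyl 2,2-dimethylpropanoate
Conditions: Ti(OiPr)4 (0.15 equiv), L-(+)-diisopropyl tartrate (0.2 equiv), t-BuOOH (0.55 equiv), 4 Å MS, CH2Cl2, −20 °C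
Reagents that add atoms: tert-butyl hydroperoxide, CC(C)(C)OO
Why: Sharpless asymmetric epoxidation run as a kinetic resolution: with this tartrate the (R)-enantiomer of 3 should react much faster and on the face that gives the erythro epoxy alcohol, so reagent control fixes the carbinol carbon (S, future C2'') and the oxirane carbon (R, future C3'') in one operation. The oxidant is kept substoichiometric so that 4 arises from the fast enantiomer only; at most half of 3 can be converted and the unreacted (S)-3 is separated.

Step 4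
Reactants: 4 4-{(S)-hydroxy[(2R)-oxiran-2-yl]methyl}phenyl 2,2-dimethylpropanoate, 5 2,4,6-trihydroxybenzaldehyde (2 equiv)
Product: 6 4-{(R)-(4-formyl-3,5-dihydroxyphenoxy)[(2R)-oxiran-2-yl]methyl}phenyl 2,2-dimethylpropanoate
Conditions: PPh3, DIAD, THF, 0 °C to rt
Reagents that add atoms: none
Why: Mitsunobu etherification; the hydroxyl of 5 para to the formyl group is the most acidic and the only one not hydrogen-bonded to it, so the monoether should form there. SN2 displacement inverts the carbinol carbon (S to R), which gives the threo relation of ether and oxirane oxygens that becomes 2,3-cis; the electron-poor aryl group and the adjacent oxirane disfavour ionisation.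

Step 5
Reactants: 6 4-{(R)-(4-formyl-3,5-dihydroxyphenoxy)[(2R)-oxiran-2-yl]methyl}phenyl 2,2-dimethylpropanoate
Product: 7 4-[(2R,3R)-6-formyl-3,5,7-trihydroxy-3,4-dihydro-2H-chromen-2-yl]phenyl 2,2-dimethylpropanoate
Conditions: AuCl3 (5 mol %), AgOTf (15 mol %), ClCH2CH2Cl, rt to 40 °C
Reagents that add atoms: none
Why: Intramolecular Friedel–Crafts epoxide–arene alkylation (6-endo attack of the ring carbon ortho to the ether oxygen on the terminal oxirane carbon), the known route from aryl glycidyl ethers to chroman-3-ols. The two ortho positions are equivalent, so the formyl group must end on C6'' between O5'' and O7''; no bond to C2'' or C3'' is broken, so the (2R,3R) cis configuration follows from 6.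

Step 6
Reactants: 7 4-[(2R,3R)-6-formyl-3,5,7-trihydroxy-3,4-dihydro-2H-chromen-2-yl]phenyl 2,2-dimethylpropanoate
Product: 8 4-[(2R,3R)-5,7-bis(benzyloxy)-6-formyl-3-hydroxy-3,4-dihydro-2H-chromen-2-yl]phenyl 2,2-dimethylpropanoate
Conditions: BnBr (2.5 equiv), K2CO3, DMF, rt to 50 °C
Reagents that add atoms: benzyl bromide, BrCc1ccccc1
Why: Williamson etherification of the two phenols that flank the formyl group; K2CO3 should not deprotonate the secondary alcohol, and with ring E acylated no quinone methide can form that would open ring F.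

Step 7
Reactants: 8 4-[(2R,3R)-5,7-bis(benzyloxy)-6-formyl-3-hydroxy-3,4-dihydro-2H-chromen-2-yl]phenyl 2,2-dimethylpropanoate, 2 4-formylphenyl 2,2-dimethylpropanoate (2 equiv)
Product: 11 4-(2-{(2R,3R)-5,7-bis(benzyloxy)-3-hydroxy-2-[4-(2,2-dimethylpropanoyloxy)phenyl]-3,4-dihydro-2H-chromen-6-yl}acetyl)phenyl 2,2-dimethylpropanoate, via tosylhydrazone 9 (not isolated), via aryldiazomethane 10 (not isolated)
Conditions: TsNHNH2, 1,4-dioxane, 60 °C; then K2CO3, 2, 110 °C
Reagents that add atoms: 4-methylbenzenesulfonohydrazide, Cc1ccc(cc1)S(=O)(=O)NN (supplies the N–NHTs unit of 9 and the diazo nitrogens of 10; none of its atoms remain in 11)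
Why: Condensation to 9, Bamford–Stevens loss of sulfinate to 10, addition of the diazo carbon to the electron-poor aldehyde 2 and 1,2-hydride shift with loss of nitrogen (formyl C–H insertion, a known ketone synthesis from tosylhydrazones and aryl aldehydes). The formyl carbon of 8 becomes the methylene that will be C3; the electron-poor aryl group of 2 migrates poorly, which favours hydride over aryl shift.

Step 8
Reactants: 11 4-(2-{(2R,3R)-5,7-bis(benzyloxy)-3-hydroxy-2-[4-(2,2-dimethylpropanoyloxy)phenyl]-3,4-dihydro-2H-chromen-6-yl}acetyl)phenyl 2,2-dimethylpropanoate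
Product: 12 4-(2-{(2R,3R)-5,7-bis(benzyloxy)-3-hydroxy-2-[4-(2,2-dimethylpropanoyloxy)phenyl]-3,4-dihydro-2H-chromen-6-yl}-2-diazoacetyl)phenyl 2,2-dimethylpropanoate
Conditions: 4-acetamidobenzenesulfonyl azide, DBU, MeCN, 0 °C to rt
Reagents that add atoms: 4-acetamidobenzenesulfonyl azide, CC(=O)Nc1ccc(cc1)S(=O)(=O)N=[N+]=[N-]
Why: Regitz diazo transfer to the benzylic methylene of an aryl benzyl ketone; DBU should deprotonate only this position, leaving the secondary alcohol and the pivalates untouched.

Step 9
Reactants: 5 2,4,6-trihydroxybenzaldehyde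
Product: 13 2,4-bis(benzyloxy)-6-hydroxybenzaldehyde
Conditions: BnBr (2.1 equiv), K2CO3, DMF, rt
Reagents that add atoms: benzyl bromide, BrCc1ccccc1
Why: Williamson etherification; the para hydroxyl and one ortho hydroxyl react, while the second ortho hydroxyl is held in the hydrogen bond to the formyl group and should stay free. That free hydroxyl directs the rhodium in step 10 and becomes O1.

Step 10
Reactants: 12 4-(2-{(2R,3R)-5,7-bis(benzyloxy)-3-hydroxy-2-[4-(2,2-dimethylpropanoyloxy)phenyl]-3,4-dihydro-2H-chromen-6-yl}-2-diazoacetyl)phenyl 2,2-dimethylpropanoate, 13 2,4-bis(benzyloxy)-6-hydroxybenzaldehyde (1.5 equiv)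
Product: 15 4-[5,7-bis(benzyloxy)-3-{(2R,3R)-5,7-bis(benzyloxy)-3-hydroxy-2-[4-(2,2-dimethylpropanoyloxy)phenyl]-3,4-dihydro-2H-chromen-6-yl}-4-oxo-4H-chromen-2-yl]phenyl 2,2-dimethylpropanoate, via 1,3-diketone 14 (not isolated)
Conditions: [Cp*Rh(MeCN)3](SbF6)2 (5 mol %), NaOAc (0.3 equiv), AcOH (1 equiv), ClCH2CH2Cl, 60 °C, slow addition of 12; then TsOH·H2O, 60 °C
Reagents that add atoms: none
Why: Proposed new method: acetate-assisted cleavage of the formyl C–H bond of 13 by the cationic Cp*Rh catalyst (trivalent rhodium), directed by the phenoxide, should give a five-membered acyl rhodacycle; 12 is decomposed at this centre to a rhodium carbene, the acyl group migrates onto the carbene carbon (C3–C4 bond) and protonolysis by AcOH releases diketone 14 and the catalyst in a redox-neutral cycle. The closest known reaction type is the Cp*Rh-catalysed annulation of salicylaldehydes with sulfoxonium ylides or with diazo-1,3-dicarbonyl compounds to chromones; new here is a donor/acceptor diazoketone whose carbene carbon carries a 2,6-dioxygenated aryl group. Ring C is then closed by 6-exo-trig attack of the ring A phenol of 14 on the aroyl carbonyl (O1–C2 bond), followed by acid-promoted dehydration of the hemiketal. No stereocentre is formed; C2'' and C3'' are remote, and the pivalate on ring E keeps the C2''–O1'' bond from ionising in acid. Regiochemistry needs no control, because the carbene carbon already bears ring D and the aroyl group, so ring D can only end on C3 and ring B on C2, and the ring A hydroxyl is the only free phenol. The selectivity that must be secured is chemoselectivity of the carbene: migratory insertion inside the rhodacycle has to outrun insertion into the benzylic C–H bonds of the flanking benzyloxy groups and Wolff rearrangement, hence a silver-free catalyst, an excess of 13 and slow addition of 12. The hindered C3–C4 bond is thus made at a planar carbene carbon inside the coordination sphere, not by attack of a crowded enolate on a doubly ortho-substituted acyl electrophile.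

Step 11
Reactants: 15 4-[5,7-bis(benzyloxy)-3-{(2R,3R)-5,7-bis(benzyloxy)-3-hydroxy-2-[4-(2,2-dimethylpropanoyloxy)phenyl]-3,4-dihydro-2H-chromen-6-yl}-4-oxo-4H-chromen-2-yl]phenyl 2,2-dimethylpropanoate
Product: 16 5,7-bis(benzyloxy)-3-[(2R,3R)-5,7-bis(benzyloxy)-3-hydroxy-2-(4-hydroxyphenyl)-3,4-dihydro-2H-chromen-6-yl]-2-(4-hydroxyphenyl)-4H-chromen-4-one
Conditions: NaOMe (3 equiv), MeOH/THF, 0 °C to rt; aq. NH4Cl
Reagents that add atoms: none
Why: Transesterification of the two aryl pivalates by methoxide; benzyl ethers, chromone and secondary alcohol should be stable, and because ring D is still benzylated no ring D phenoxide can add to C2 of ring C. Low temperature and short exposure limit base-mediated epimerisation at C2''.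

Step 12
Reactants: 16 5,7-bis(benzyloxy)-3-[(2R,3R)-5,7-bis(benzyloxy)-3-hydroxy-2-(4-hydroxyphenyl)-3,4-dihydro-2H-chromen-6-yl]-2-(4-hydroxyphenyl)-4H-chromen-4-one
Product: 17 5,7-dihydroxy-2-(4-hydroxyphenyl)-3-[(2R,3R)-3,5,7-trihydroxy-2-(4-hydroxyphenyl)-3,4-dihydro-2H-chromen-6-yl]-4H-chromen-4-one
Conditions: H2 (1 atm), Pd(OH)2/C, THF/MeOH, rt
Reagents that add atoms: none
Why: Hydrogenolysis of the four benzyl ethers under neutral conditions; the tetrasubstituted, conjugated C2=C3 bond of the chromone should not be reduced and the stereocentres are untouched.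

## Compound list

1 | 4-hydroxybenzaldehyde | O=Cc1ccc(O)cc1 | starting material
2 | 4-formylphenyl 2,2-dimethylpropanoate | CC(C)(C)C(=O)Oc1ccc(C=O)cc1 | intermediate
3 | rac-4-(1-hydroxyprop-2-en-1-yl)phenyl 2,2-dimethylpropanoate | CC(C)(C)C(=O)Oc1ccc(C(O)C=C)cc1 | intermediate
4 | 4-{(S)-hydroxy[(2R)-oxiran-2-yl]methyl}phenyl 2,2-dimethylpropanoate | CC(C)(C)C(=O)Oc1ccc([C@H](O)[C@H]2CO2)cc1 | intermediate
5 | 2,4,6-trihydroxybenzaldehyde | O=Cc1c(O)cc(O)cc1O | starting material
6 | 4-{(R)-(4-formyl-3,5-dihydroxyphenoxy)[(2R)-oxiran-2-yl]methyl}phenyl 2,2-dimethylpropanoate | O=Cc1c(O)cc(O[C@H](c2ccc(OC(=O)C(C)(C)C)cc2)[C@H]2CO2)cc1O | intermediate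
7 | 4-[(2R,3R)-6-formyl-3,5,7-trihydroxy-3,4-dihydro-2H-chromen-2-yl]phenyl 2,2-dimethylpropanoate | O=Cc1c(O)cc2c(c1O)C[C@@H](O)[C@@H](c1ccc(OC(=O)C(C)(C)C)cc1)O2 | intermediate
8 | 4-[(2R,3R)-5,7-bis(benzyloxy)-6-formyl-3-hydroxy-3,4-dihydro-2H-chromen-2-yl]phenyl 2,2-dimethylpropanoate | O=Cc1c(OCc2ccccc2)cc2c(c1OCc1ccccc1)C[C@@H](O)[C@@H](c1ccc(OC(=O)C(C)(C)C)cc1)O2 | intermediate
9 | N'-[(E)-{(2R,3R)-5,7-bis(benzyloxy)-3-hydroxy-2-[4-(2,2-dimethylpropanoyloxy)phenyl]-3,4-dihydro-2H-chromen-6-yl}methylidene]-4-methylbenzenesulfonohydrazide | Cc1ccc(cc1)S(=O)(=O)N/N=C/c1c(OCc2ccccc2)cc2c(c1OCc1ccccc1)C[C@@H](O)[C@@H](c1ccc(OC(=O)C(C)(C)C)cc1)O2 | intermediate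
10 | 4-[(2R,3R)-5,7-bis(benzyloxy)-6-(diazomethyl)-3-hydroxy-3,4-dihydro-2H-chromen-2-yl]phenyl 2,2-dimethylpropanoate | [N-]=[N+]=Cc1c(OCc2ccccc2)cc2c(c1OCc1ccccc1)C[C@@H](O)[C@@H](c1ccc(OC(=O)C(C)(C)C)cc1)O2 | intermediate
11 | 4-(2-{(2R,3R)-5,7-bis(benzyloxy)-3-hydroxy-2-[4-(2,2-dimethylpropanoyloxy)phenyl]-3,4-dihydro-2H-chromen-6-yl}acetyl)phenyl 2,2-dimethylpropanoate | CC(C)(C)C(=O)Oc1ccc(cc1)C(=O)Cc1c(OCc2ccccc2)cc2c(c1OCc1ccccc1)C[C@@H](O)[C@@H](c1ccc(OC(=O)C(C)(C)C)cc1)O2 | intermediate
12 | 4-(2-{(2R,3R)-5,7-bis(benzyloxy)-3-hydroxy-2-[4-(2,2-dimethylpropanoyloxy)phenyl]-3,4-dihydro-2H-chromen-6-yl}-2-diazoacetyl)phenyl 2,2-dimethylpropanoate | CC(C)(C)C(=O)Oc1ccc(cc1)C(=O)C(=[N+]=[N-])c1c(OCc2ccccc2)cc2c(c1OCc1ccccc1)C[C@@H](O)[C@@H](c1ccc(OC(=O)C(C)(C)C)cc1)O2 | intermediate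
13 | 2,4-bis(benzyloxy)-6-hydroxybenzaldehyde | O=Cc1c(O)cc(OCc2ccccc2)cc1OCc1ccccc1 | intermediate
14 | 4-(3-[2,4-bis(benzyloxy)-6-hydroxyphenyl]-2-{(2R,3R)-5,7-bis(benzyloxy)-3-hydroxy-2-[4-(2,2-dimethylpropanoyloxy)phenyl]-3,4-dihydro-2H-chromen-6-yl}-3-oxopropanoyl)phenyl 2,2-dimethylpropanoate (central carbon not defined, keto and enol forms) | O=C(c1c(O)cc(OCc2ccccc2)cc1OCc1ccccc1)C(C(=O)c1ccc(OC(=O)C(C)(C)C)cc1)c1c(OCc2ccccc2)cc2c(c1OCc1ccccc1)C[C@@H](O)[C@@H](c1ccc(OC(=O)C(C)(C)C)cc1)O2 | intermediate
15 | 4-[5,7-bis(benzyloxy)-3-{(2R,3R)-5,7-bis(benzyloxy)-3-hydroxy-2-[4-(2,2-dimethylpropanoyloxy)phenyl]-3,4-dihydro-2H-chromen-6-yl}-4-oxo-4H-chromen-2-yl]phenyl 2,2-dimethylpropanoate | O=c1c(-c2c(OCc3ccccc3)cc3c(c2OCc2ccccc2)C[C@@H](O)[C@@H](c2ccc(OC(=O)C(C)(C)C)cc2)O3)c(-c2ccc(OC(=O)C(C)(C)C)cc2)oc2cc(OCc3ccccc3)cc(OCc3ccccc3)c12 | intermediate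
16 | 5,7-bis(benzyloxy)-3-[(2R,3R)-5,7-bis(benzyloxy)-3-hydroxy-2-(4-hydroxyphenyl)-3,4-dihydro-2H-chromen-6-yl]-2-(4-hydroxyphenyl)-4H-chromen-4-one | O=c1c(-c2c(OCc3ccccc3)cc3c(c2OCc2ccccc2)C[C@@H](O)[C@@H](c2ccc(O)cc2)O3)c(-c2ccc(O)cc2)oc2cc(OCc3ccccc3)cc(OCc3ccccc3)c12 | intermediate
17 | 5,7-dihydroxy-2-(4-hydroxyphenyl)-3-[(2R,3R)-3,5,7-trihydroxy-2-(4-hydroxyphenyl)-3,4-dihydro-2H-chromen-6-yl]-4H-chromen-4-one | O=c1c(-c2c(O)cc3c(c2O)C[C@@H](O)[C@@H](c2ccc(O)cc2)O3)c(-c2ccc(O)cc2)oc2cc(O)cc(O)c12 | target

## Step count and least certain steps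

Total step count: 12. Longest linear sequence: 11 steps (steps 1 to 8, then 10 to 12, from 1); step 9 is a one-step branch from 5.

**Step 10 (key step, proposed new method).** The most likely failure is loss of chemoselectivity of the carbene. Insertion into the benzylic C–H bonds of the two benzyloxy groups beside the carbene carbon, or Wolff rearrangement, could outrun a migratory insertion that is slowed by crowding at rhodium. The fallback uses known chemistry and sets out from 11. Soft enolisation (MgBr2·OEt2, iPr2NEt) and C-acylation with 2,4,6-trifluorobenzoyl chloride, which also acylates the 3''-hydroxyl, would give the fluorinated 2-aryl-1,3-diketone F1. K2CO3 in DMF would then close ring C by intramolecular SNAr of the enolate oxygen on an ortho fluorine, giving the 5,7-difluorochromone F2. Sodium benzyloxide (BnOH, NaH, DMF) would replace both activated fluorines and cleave the two pivalates and the fluorobenzoate, which returns the route to 16.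

**Step 5.** The activated oxirane may open at the internal carbon (5-exo closure) or rearrange by hydride shift before the formyl-deactivated ring attacks, since the formyl group lowers the nucleophilicity of ring D. The fallback replaces electrophilic aromatic substitution by a cross-electrophile coupling and sets out from 6. Iodination with N-iodosuccinimide at one of the two equivalent positions ortho to the ether oxygen would give the aryl iodide F3. Nickel-catalysed reductive coupling (NiCl2(dme), 2,2'-bipyridine, NaI, Zn, Et3N·HCl), in which iodide opens the oxirane at its terminal carbon, would close ring F and return the route to 7.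

**Step 7.** The hindered, electron-rich diazoalkane 10 may lose nitrogen before it meets the aldehyde, leading to carbene insertion into a neighbouring benzyloxy group or azine formation. The ketone 11 may also condense with excess 2. The fallback builds the same bond by olefination and sets out from 2 and 8. Aldehyde 2 would be converted with HC(OMe)3 and an acid catalyst into the dimethyl acetal F4, and with P(OEt)3 and BF3·OEt2 into the α-methoxybenzylphosphonate F5. Horner–Wadsworth–Emmons reaction of lithiated F5 (LiN(SiMe3)2, THF, −78 °C) with 8 would give the enol ether F6, and mild aqueous acid would hydrolyse it to 11.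

**Step 4.** Alkylation may occur at an ortho hydroxyl or twice, and configuration may erode if the activated benzylic alcohol ionises. The fallback separates activation from displacement and sets out from 4. MsCl and Et3N would give the mesylate F7 with retention. The preformed mono-potassium salt of 5 (K2CO3, 1 equiv, DMF), which is the para phenoxide, would displace it with inversion and return the route to 6.

## Further compounds

F1 | step 10 | (2R,3R)-5,7-bis(benzyloxy)-2-[4-(2,2-dimethylpropanoyloxy)phenyl]-6-{1,3-dioxo-1-[4-(2,2-dimethylpropanoyloxy)phenyl]-3-(2,4,6-trifluorophenyl)propan-2-yl}-3,4-dihydro-2H-chromen-3-yl 2,4,6-trifluorobenzoate | O=C(c1c(F)cc(F)cc1F)C(C(=O)c1ccc(OC(=O)C(C)(C)C)cc1)c1c(OCc2ccccc2)cc2c(c1OCc1ccccc1)C[C@@H](OC(=O)c1c(F)cc(F)cc1F)[C@@H](c1ccc(OC(=O)C(C)(C)C)cc1)O2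
F2 | step 10 | (2R,3R)-5,7-bis(benzyloxy)-6-{5,7-difluoro-4-oxo-2-[4-(2,2-dimethylpropanoyloxy)phenyl]-4H-chromen-3-yl}-2-[4-(2,2-dimethylpropanoyloxy)phenyl]-3,4-dihydro-2H-chromen-3-yl 2,4,6-trifluorobenzoate | O=c1c(-c2c(OCc3ccccc3)cc3c(c2OCc2ccccc2)C[C@@H](OC(=O)c2c(F)cc(F)cc2F)[C@@H](c2ccc(OC(=O)C(C)(C)C)cc2)O3)c(-c2ccc(OC(=O)C(C)(C)C)cc2)oc2cc(F)cc(F)c12
F3 | step 5 | 4-{(R)-(4-formyl-3,5-dihydroxy-2-iodophenoxy)[(2R)-oxiran-2-yl]methyl}phenyl 2,2-dimethylpropanoate | O=Cc1c(O)cc(O[C@H](c2ccc(OC(=O)C(C)(C)C)cc2)[C@H]2CO2)c(I)c1O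
F4 | step 7 | 4-(dimethoxymethyl)phenyl 2,2-dimethylpropanoate | COC(OC)c1ccc(OC(=O)C(C)(C)C)cc1
F5 | step 7 | 4-[(diethoxyphosphoryl)(methoxy)methyl]phenyl 2,2-dimethylpropanoate | CCOP(=O)(OCC)C(OC)c1ccc(OC(=O)C(C)(C)C)cc1
F6 | step 7 | 4-(2-{(2R,3R)-5,7-bis(benzyloxy)-3-hydroxy-2-[4-(2,2-dimethylpropanoyloxy)phenyl]-3,4-dihydro-2H-chromen-6-yl}-1-methoxyethenyl)phenyl 2,2-dimethylpropanoate (alkene geometry not defined) | COC(=Cc1c(OCc2ccccc2)cc2c(c1OCc1ccccc1)C[C@@H](O)[C@@H](c1ccc(OC(=O)C(C)(C)C)cc1)O2)c1ccc(OC(=O)C(C)(C)C)cc1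
F7 | step 4 | 4-{(S)-(methanesulfonyloxy)[(2R)-oxiran-2-yl]methyl}phenyl 2,2-dimethylpropanoate | CC(C)(C)C(=O)Oc1ccc([C@H](OS(C)(=O)=O)[C@H]2CO2)cc1
A1 | alternative 1 | 5,7-bis(benzyloxy)-2-[4-(benzyloxy)phenyl]-3-iodo-4H-chromen-4-one | O=c1c(I)c(-c2ccc(OCc3ccccc3)cc2)oc2cc(OCc3ccccc3)cc(OCc3ccccc3)c12
A2 | alternative 1 | 2-{(2R,3R)-3,5,7-tris(benzyloxy)-2-[4-(benzyloxy)phenyl]-3,4-dihydro-2H-chromen-6-yl}-4,4,5,5-tetramethyl-1,3,2-dioxaborolane | CC1(C)OB(OC1(C)C)c1c(OCc2ccccc2)cc2c(c1OCc1ccccc1)C[C@@H](OCc1ccccc1)[C@@H](c1ccc(OCc3ccccc3)cc1)O2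
A3 | alternative 2 | 5,7-bis(benzyloxy)-3-[2,6-bis(benzyloxy)-4-hydroxyphenyl]-2-[4-(benzyloxy)phenyl]-4H-chromen-4-one | O=c1c(-c2c(OCc3ccccc3)cc(O)cc2OCc2ccccc2)c(-c2ccc(OCc3ccccc3)cc2)oc2cc(OCc3ccccc3)cc(OCc3ccccc3)c12
A4 | alternative 2 | 5,7-bis(benzyloxy)-3-{(2R)-5,7-bis(benzyloxy)-2-[4-(benzyloxy)phenyl]-3-oxo-3,4-dihydro-2H-chromen-6-yl}-2-[4-(benzyloxy)phenyl]-4H-chromen-4-one | O=c1c(-c2c(OCc3ccccc3)cc3c(c2OCc2ccccc2)CC(=O)[C@@H](c2ccc(OCc4ccccc4)cc2)O3)c(-c2ccc(OCc3ccccc3)cc2)oc2cc(OCc3ccccc3)cc(OCc3ccccc3)c12
A5 | alternative 3 | 1-[2,4-bis(benzyloxy)-6-hydroxyphenyl]-3-[4-(benzyloxy)phenyl]prop-2-yn-1-one | O=C(C#Cc1ccc(OCc2ccccc2)cc1)c1c(O)cc(OCc2ccccc2)cc1OCc1ccccc1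
A6 | alternative 3 | (2R,3R)-3,5,7-tris(benzyloxy)-2-[4-(benzyloxy)phenyl]-6-bromo-3,4-dihydro-2H-chromene | Brc1c(OCc2ccccc2)cc2c(c1OCc1ccccc1)C[C@@H](OCc1ccccc1)[C@@H](c1ccc(OCc3ccccc3)cc1)O2
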